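**Retrosynthetic overview**

1. Locants (longipinane numbering): C1 ketone, C2=C3 (CH3 on C3), C4 and C11 bridgeheads, C5, C6 (gem-dimethyl), C7 (O-tiglate), C8, C9 (O-angelate), C10 (quaternary, CH3); the cyclobutane is C4–C5–C11–C10.
2. Esters last: angelate on O9 by mixed-anhydride acylation; tiglate on O7 by Evans–Tishchenko reduction of a 7-hydroxy-9-ketone, which also sets C9 anti to C7; O7 comes from ligand-controlled β-borylation of the C9 enone, itself the product of a Stork–Danheiser transposition.
3. Key disconnection: C7–C8 and C9–C10 of the seven-membered ring. Ethoxyethyne is inserted into the C7–C10 bond of a tricyclic precursor in which the C7 ketone still bridges C10 and C5 (a bicyclo[2.1.1]hexan-2-one); the C10 methyl is carried as CO2CH3 and reduced afterwards.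
4. Enabling feature: the C7 ketone, flanked by quaternary C6 and by the ester-bearing cyclobutane carbon C10, is a strained, non-enolizable β-keto ester. An alkoxide at C7 cleaves C7–C10 to an ester enolate at C10, and the cis-1,3 cyclobutane carbons C5/C10 force re-closure onto C9.
5. Ring order: cyclobutane with its temporary C6–C7 bridge (crossed [2+2] photocycloaddition of an acyclic dienone), then the cyclohexenone C1–C4/C10/C11 (desymmetrizing aldol of the meso diketone, sets absolute configuration), then the seven-membered ring (key step).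

Key step: step 7

Remark on the chemistry: the C9 ester is read from the SMILES as (Z)-2-methylbut-2-enoate (angelate) and the C7 ester as (E)-2-methylbut-2-enoate (tiglate); the alkylidene geometry of 8 and the two acetyl-bearing centres of 9 are not controlled and do not need to be.

**Route**

Step 1
Reactants: 1 2,2-dimethylbut-3-enoic acid; 2 potassium methyl malonate
Product: 4 methyl 4,4-dimethyl-3-oxohex-5-enoate, via acyl imidazole 3 (not isolated)
Conditions: CDI, THF, 23 °C; then 2, MgCl2, Et3N, MeCN, 23→45 °C; 1 M HCl
Reagents that add atoms: potassium methyl malonate 2, [K+].[O-]C(=O)CC(=O)OC; 1,1'-carbonyldiimidazole, O=C(n1ccnc1)n1ccnc1 (imidazolyl group of 3 only)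
Why: Masamune–Brooks C-acylation of magnesium methyl malonate by the acyl imidazole, followed by decarboxylation, is a standard β-keto ester synthesis that tolerates the α-quaternary centre and the terminal alkene.

Step 2
Reactants: 4 methyl 4,4-dimethyl-3-oxohex-5-enoate; 5 but-3-en-2-one
Product: 6 methyl (5E)-4,4-dimethyl-3,7-dioxooct-5-enoate
Conditions: 5 (5 equiv), RuCl2(=CH-C6H4-2-OiPr)(H2IMes) (second-generation Hoveyda–Grubbs catalyst, 5 mol%), CH2Cl2, 40 °C
Reagents that add atoms: but-3-en-2-one 5, C=CC(C)=O
Why: Olefin cross-metathesis of the hindered, non-dimerizing terminal alkene with excess enone should give the conjugated enone as the thermodynamically preferred E isomer.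

Step 3
Reactants: 6 methyl (5E)-4,4-dimethyl-3,7-dioxooct-5-enoate; 7 2-oxopropanal (methylglyoxal)
Product: 8 methyl (5E)-4,4-dimethyl-3,7-dioxo-2-(2-oxopropylidene)oct-5-enoate
Conditions: 7 (40 wt% in H2O), piperidinium acetate (10 mol%), CH2Cl2, 0→23 °C; used crude
Reagents that add atoms: 2-oxopropanal 7, CC(=O)C=O
Why: Knoevenagel condensation of the β-keto ester methylene with the aldehyde carbonyl of methylglyoxal (much more electrophilic than its ketone) gives the alkylidene β-keto ester, whose alkene geometry is lost in step 4.

Step 4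
Reactants: 8 methyl (5E)-4,4-dimethyl-3,7-dioxo-2-(2-oxopropylidene)oct-5-enoate
Product: 9 methyl 5,6-diacetyl-3,3-dimethyl-2-oxobicyclo[2.1.1]hexane-1-carboxylate (meso isomer; both acetyl groups anti to the ketone bridge)
Conditions: hν (365 nm LED), degassed MeCN (5 mM), 23 °C
Reagents that add atoms: none
Why: Crossed intramolecular [2+2] enone–alkene photocycloaddition of a hexa-1,5-dien-3-one (rule of five: 1,5-closure between the enone β-carbon C11 and C5, then collapse of the C10/C4 1,4-diradical) should form the cyclobutane C4–C5–C11–C10 with C6–C7 as a two-atom bridge that fixes C5 and C10 cis; the acetyl-bearing centres C4 and C11 are epimerizable, so any isomer mixture converges in step 5.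

Step 5
Reactants: 9 methyl 5,6-diacetyl-3,3-dimethyl-2-oxobicyclo[2.1.1]hexane-1-carboxylate
Product: 10 methyl 3,9,9-trimethyl-5,8-dioxotricyclo[4.3.0.0^{2,7}]non-3-ene-7-carboxylate (C1 enone ring closed; C7 ketone still bonded to C10; CO2CH3 on C10)
Conditions: 9-amino-9-deoxy-epi-quinine (20 mol%; or its quinidine-derived pseudoenantiomer, whichever gives 10), CF3CO2H (40 mol%), toluene, 4 Å MS, 23→40 °C
Reagents that add atoms: none
Why: Primary-amine-catalysed intramolecular (enolendo) aldol condensation that differentiates the two enantiotopic acetyl groups of the meso diketone (the known desymmetrization of 4-substituted heptane-2,6-diones to 5-substituted 3-methylcyclohex-2-enones) should close the cyclohexenone and fix the absolute configuration at C4, C5, C10 and C11 under catalyst control, the acetyl-bearing carbons equilibrating through the enamine so that the isomer able to bridge is drained.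

Step 6
Reactants: 10 tricyclic enone keto ester
Product: 11 1,3-dioxolane (ethylene ketal) of the C1 carbonyl of 10
Conditions: (TMSOCH2)2, TMSOTf (5 mol%), CH2Cl2, −78→−20 °C; pyridine quench
Reagents that add atoms: 1,2-bis(trimethylsilyloxy)ethane, C[Si](C)(C)OCCO[Si](C)(C)C
Why: Silyl-transfer ketalization protects the enone carbonyl without moving the double bond (migration would place it at a bridgehead) and leaves the C7 ketone, flanked by two quaternary carbons, free.

Step 7
Reactants: 11 ketal keto ester; 12 ethoxyethyne
Product: 15 ring-expanded vinylogous ester (9-ethoxy-8-en-7-one in the new seven-membered ring; CO2CH3 on C10; C1 dioxolane), via lithium alkoxide 13 (not isolated), via ynone ester enolate 14 (not isolated)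
Conditions: 12, n-BuLi, THF, −78 °C; add 11, −78→0 °C; t-BuOH (2 equiv), 0→23 °C; aq. NH4Cl
Reagents that add atoms: ethoxyethyne 12, C#COCC; n-butyllithium, [Li]CCCC (lithium counter-ion of 13 and 14 only)
Why: Proposed new method: lithium ethoxyacetylide adds to the C7 ketone (the only ketone; the hindered ester and the ketal are spectators) to give alkoxide 13, whose strain-assisted retro-aldol (retro-Claisen-type) cleavage of C7–C10 gives ester enolate 14 tethered to an ethoxy-ynone, and intramolecular conjugate addition of C10 to the ethoxy-bearing alkyne carbon C9 with protonation at C8 gives 15, so that C8–C7 and C9–C10 are formed and C7–C10 is broken in one flask. The closest known reaction types are alkoxide-triggered retro-aldol/Michael (1,3-shift) two-carbon ring expansions of 1-alkenyl- and 1-alkynylcycloalkanols that carry an anion-stabilizing group on the migrating carbon, and the insertion of alkynoates or arynes into the C(α)–C(=O) bond of β-keto esters through cyclobutenoxide fragmentation; a version started by external acetylide addition to a non-enolizable β-keto ester has not been shown. The seven-membered ring closes by 7-endo-dig attack on the alkyne. C10, the only new stereocentre, passes through the planar enolate and is re-formed with C9 on the face cis to the C5 side chain, because the cyclobutane holds C5 and C10 1,3-cis and the four-atom tether cannot reach the other face, so the ester ends anti to the new ring where the methyl must be. The step needs C7–C10 rather than C7–C6 cleavage (secured by the ester, the only anion-stabilizing group), C-attack at C9 rather than 1,2-addition (secured by the push–pull polarization of the alkoxy-ynone and by ring size), and no loss of acetylide by retro-addition (disfavoured because that would rebuild the strained bicyclo[2.1.1]hexanone).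

Step 8
Reactants: 15 ring-expanded vinylogous ester
Product: 16 7-hydroxy-9-ethoxy-8-ene carbaldehyde (CHO on C10; C1 dioxolane; both C7 epimers)
Conditions: i-Bu2AlH (3.2 equiv), CH2Cl2, −78 °C; aq. Rochelle salt
Reagents that add atoms: none
Why: i-Bu2AlH reduction at −78 °C should deliver 1,2-hydride to the vinylogous ester carbonyl and stop the hindered methyl ester at the aldehyde (stable tetrahedral aluminate); the configuration at C7 does not matter because it is erased in step 10.

Step 9
Reactants: 16 hydroxy aldehyde
Product: 18 7-hydroxy-9-ethoxy-8-ene with CH3 on C10 (C1 dioxolane; both C7 epimers), via hydrazone 17 (not isolated)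
Conditions: N2H4·H2O, EtOH, 70 °C; concentrate; KOt-Bu, DMSO, 23 °C
Reagents that add atoms: hydrazine, NN (supplies only the two nitrogens of 17; nothing but hydrogen stays in 18)
Why: Wolff–Kishner reduction converts the non-enolizable aldehyde into the C10 methyl group under basic conditions that the acid-labile vinylogous hemiacetal and the ketal survive.

Step 10
Reactants: 18 hydroxy enol ether
Product: 19 longipina-2,7-diene-1,9-dione
Conditions: 0.5 M HCl (aq.), THF, 0→23 °C
Reagents that add atoms: water, O
Why: Stork–Danheiser transposition: acid ionizes the vinylogous hemiacetal at C7, water adds at the ethoxy-bearing C9 and ethanol is lost to give the C9 ketone conjugated to the new C7=C8 bond, while the same acid hydrolyses the dioxolane.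

Step 11
Reactants: 19 longipina-2,7-diene-1,9-dione
Product: 21 (7R)-7-hydroxylongipin-2-ene-1,9-dione, via boronate 20 (not isolated)
Conditions: B2pin2, CuCl (5 mol%), NaOt-Bu (10 mol%), (R,R)-2,3-bis(tert-butylmethylphosphino)quinoxaline (6 mol%; enantiomer chosen to give 7R), MeOH (2 equiv), THF, 23 °C; then 30% H2O2, pH 7 buffer, 0 °C
Reagents that add atoms: bis(pinacolato)diboron, CC1(C)OB(OC1(C)C)B1OC(C)(C)C(C)(C)O1 (boryl group of 20); hydrogen peroxide, OO (oxygen on C7 of 21)
Why: Copper-catalysed conjugate borylation with a chiral bisphosphine adds boron to C7 of the disubstituted C9 enone (the β,β-disubstituted bicyclic C1 enone reacts far more slowly) on the face selected by the ligand, and oxidation of the C–B bond with retention gives the (7R) alcohol.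

Step 12
Reactants: 21 (7R)-7-hydroxylongipin-2-ene-1,9-dione; 22 (E)-2-methylbut-2-enal
Product: 23 (7R,9R)-9-hydroxy-7-[(E)-2-methylbut-2-enoyloxy]longipin-2-en-1-one
Conditions: 22 (6 equiv), SmI2 (0.3 equiv), THF, −10 °C
Reagents that add atoms: (E)-2-methylbut-2-enal 22, C/C=C(\C)C=O
Why: Evans–Tishchenko reduction: a trivalent samarium alkoxide templates hemiacetal formation between O7 and the aldehyde and intramolecular hydride transfer to the C9 ketone, which sets the C9 hydroxyl anti (trans) to O7 through the six-membered chelate and leaves O7 as the tiglate, the unchelated enone being untouched.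

Step 13
Reactants: 23 (7R,9R)-9-hydroxy-7-tigloyloxy enone; 24 (Z)-2-methylbut-2-enoic acid (angelic acid)
Product: 25 target: (7R,9R)-9-[(Z)-2-methylbut-2-enoyloxy]-7-[(E)-2-methylbut-2-enoyloxy]longipin-2-en-1-one
Conditions: 24, 2,4,6-Cl3C6H2COCl, Et3N, toluene, 23 °C; then 23, toluene, 80 °C
Reagents that add atoms: (Z)-2-methylbut-2-enoic acid 24, C/C=C(/C)C(=O)O
Why: Yamaguchi-type acylation with the preformed mixed anhydride of angelic acid, without nucleophilic catalysts, is the standard way to esterify a hindered secondary alcohol as the angelate without Z-to-E isomerization; no stereocentre is affected.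

**Compound list**

1 | 2,2-dimethylbut-3-enoic acid | C=CC(C)(C)C(=O)O | starting material
2 | potassium methyl malonate | [K+].[O-]C(=O)CC(=O)OC | starting material
3 | 1-(2,2-dimethylbut-3-enoyl)imidazole | C=CC(C)(C)C(=O)n1ccnc1 | intermediate
4 | methyl 4,4-dimethyl-3-oxohex-5-enoate | C=CC(C)(C)C(=O)CC(=O)OC | intermediate
5 | but-3-en-2-one | C=CC(C)=O | starting material
6 | methyl (5E)-4,4-dimethyl-3,7-dioxooct-5-enoate | CC(=O)/C=C/C(C)(C)C(=O)CC(=O)OC | intermediate
7 | 2-oxopropanal (methylglyoxal) | CC(=O)C=O | starting material
8 | methyl (5E)-4,4-dimethyl-3,7-dioxo-2-(2-oxopropylidene)oct-5-enoate (alkylidene geometry not controlled) | CC(=O)/C=C/C(C)(C)C(=O)C(=CC(C)=O)C(=O)OC | intermediate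
9 | methyl 5,6-diacetyl-3,3-dimethyl-2-oxobicyclo[2.1.1]hexane-1-carboxylate (meso; acetyl epimers converge in step 5) | O=C1C(C)(C)[C@@H]2[C@@H](C(C)=O)[C@@]1(C(=O)OC)[C@H]2C(C)=O | intermediate
10 | methyl 3,9,9-trimethyl-5,8-dioxotricyclo[4.3.0.0^{2,7}]non-3-ene-7-carboxylate | O=C1C(C)(C)[C@@H]2[C@H]3C(=O)C=C(C)[C@@H]2[C@]31C(=O)OC | intermediate
11 | C1 ethylene ketal of 10 | O=C1C(C)(C)[C@@H]2[C@H]3C4(OCCO4)C=C(C)[C@@H]2[C@]31C(=O)OC | intermediate
12 | ethoxyethyne | C#COCC | starting material
13 | lithium alkoxide of the C7 ethoxyethynyl carbinol (configuration at C7 immaterial) | [Li+].[O-]C1(C#COCC)C(C)(C)[C@@H]2[C@H]3C4(OCCO4)C=C(C)[C@@H]2[C@]31C(=O)OC | intermediate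
14 | lithium ester enolate at C10 with the 3-ethoxyprop-2-ynoyl group on C6 | [Li+].CCOC#CC(=O)C(C)(C)[C@@H]1[C@H]2C3(OCCO3)C=C(C)[C@@H]1C2=C([O-])OC | intermediate
15 | ring-expanded vinylogous ester (9-ethoxy-8-en-7-one; CO2CH3 on C10; C1 dioxolane) | CCOC1=CC(=O)C(C)(C)[C@@H]2[C@H]3C4(OCCO4)C=C(C)[C@@H]2[C@]31C(=O)OC | intermediate
16 | 7-hydroxy-9-ethoxy-8-ene with CHO on C10 (C1 dioxolane; C7 epimers) | CCOC1=CC(O)C(C)(C)[C@@H]2[C@H]3C4(OCCO4)C=C(C)[C@@H]2[C@]31C=O | intermediate
17 | hydrazone of 16 | CCOC1=CC(O)C(C)(C)[C@@H]2[C@H]3C4(OCCO4)C=C(C)[C@@H]2[C@]31C=NN | intermediate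
18 | 7-hydroxy-9-ethoxy-8-ene with CH3 on C10 (C1 dioxolane; C7 epimers) | CCOC1=CC(O)C(C)(C)[C@@H]2[C@H]3C4(OCCO4)C=C(C)[C@@H]2[C@]31C | intermediate
19 | longipina-2,7-diene-1,9-dione | O=C1C=CC(C)(C)[C@@H]2[C@H]3C(=O)C=C(C)[C@@H]2[C@]31C | intermediate
20 | (7R)-7-(4,4,5,5-tetramethyl-1,3,2-dioxaborolan-2-yl)longipin-2-ene-1,9-dione | O=C1C[C@@H](B4OC(C)(C)C(C)(C)O4)C(C)(C)[C@@H]2[C@H]3C(=O)C=C(C)[C@@H]2[C@]31C | intermediate
21 | (7R)-7-hydroxylongipin-2-ene-1,9-dione | O=C1C[C@@H](O)C(C)(C)[C@@H]2[C@H]3C(=O)C=C(C)[C@@H]2[C@]31C | intermediate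
22 | (E)-2-methylbut-2-enal (tiglic aldehyde) | C/C=C(\C)C=O | starting material
23 | (7R,9R)-9-hydroxy-7-[(E)-2-methylbut-2-enoyloxy]longipin-2-en-1-one | O[C@@H]1C[C@@H](OC(=O)/C(C)=C/C)C(C)(C)[C@@H]2[C@H]3C(=O)C=C(C)[C@@H]2[C@]31C | intermediate
24 | (Z)-2-methylbut-2-enoic acid (angelic acid) | C/C=C(/C)C(=O)O | starting material
25 | (7R,9R)-9-[(Z)-2-methylbut-2-enoyloxy]-7-[(E)-2-methylbut-2-enoyloxy]longipin-2-en-1-one | C/C=C(/C)C(=O)O[C@@H]1C[C@@H](OC(=O)/C(C)=C/C)C(C)(C)[C@@H]2[C@H]3C(=O)C=C(C)[C@@H]2[C@]31C | target

**Step count and risks**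

Total step count: 13. Longest linear sequence: 13 steps (fully linear, 1 → 25).

Three steps most likely to fail:

Step 7 (Proposed new method). What may go wrong: after the retro-aldol opening the C10 enolate may be quenched before it closes on the alkoxy-ynone (slow 7-endo-dig addition), or the acetylide may add too slowly to the hindered ketone. The fallback uses known reactions and builds the same ring stepwise from the opened chain. It sets out from 11. Lithium N,O-dimethylhydroxylamide, LiN(OMe)Me, in THF opens the strained β-keto ester by retro-Claisen cleavage of C7–C10 to the ring-opened Weinreb amide ester F1. Ethoxyethynyllithium (from 12 and n-BuLi, excess, −78 °C) converts the Weinreb amide into the ring-opened ethoxy-ynone ester F2. Cs2CO3 in THF/t-BuOH (or catalytic KOt-Bu) then closes the seven-membered ring by intramolecular Michael addition of the C10 ester enolate, and the sequence comes back to the route at 15.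

Step 5. What may go wrong: poor discrimination between the two enantiotopic acetyl groups, or attack of the primary amine on the strained C7 ketone with retro-Claisen opening. The fallback replaces catalytic desymmetrization by resolution. It sets out from 9; TsOH in benzene with azeotropic removal of water effects the aldol condensation through the enol and gives 10 together with the enantiomer of 10 F3. The racemate is separated by preparative chromatography on a chiral stationary phase (amylose tris(3,5-dimethylphenylcarbamate)), and the route is rejoined at 10.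

Step 12. What may go wrong: the unsaturated aldehyde may be a poor hydride donor or be consumed by pinacol coupling and conjugate reduction, and the acyl group may migrate between O7 and O9. The fallback reverses the order of the two acylations with a sacrificial acetate. It sets out from 21. Evans–Tishchenko reduction with acetaldehyde (SmI2 0.3 equiv, THF, −10 °C) gives the anti 7-acetoxy-9-hydroxy enone F4. Acylation of O9 with the angelic mixed anhydride as in step 13 gives the 7-acetoxy-9-angeloyloxy enone F5. Selective methanolysis of the acetate (K2CO3, MeOH, 0 °C) gives the 7-hydroxy-9-angeloyloxy enone F6, and tigloyl chloride in pyridine/CH2Cl2 at 0 °C then acylates O7, which brings the sequence back at 25.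

**Further compounds**

F1 | step 7 | ring-opened Weinreb amide ester (N-methoxy-N-methylamide at C7 on C6; C10 as CH–CO2CH3, epimers; C1 dioxolane) | CON(C)C(=O)C(C)(C)[C@@H]1[C@H]2C3(OCCO3)C=C(C)[C@@H]1C2C(=O)OC
F2 | step 7 | ring-opened ethoxy-ynone ester (3-ethoxyprop-2-ynoyl on C6; C10 as CH–CO2CH3, epimers; C1 dioxolane) | CCOC#CC(=O)C(C)(C)[C@@H]1[C@H]2C3(OCCO3)C=C(C)[C@@H]1C2C(=O)OC
F3 | step 5 | enantiomer of 10 | O=C1C(C)(C)[C@H]2[C@@H]3C(=O)C=C(C)[C@H]2[C@@]31C(=O)OC
F4 | step 12 | (7R,9R)-7-acetoxy-9-hydroxylongipin-2-en-1-one | O[C@@H]1C[C@@H](OC(C)=O)C(C)(C)[C@@H]2[C@H]3C(=O)C=C(C)[C@@H]2[C@]31C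
F5 | step 12 | (7R,9R)-7-acetoxy-9-[(Z)-2-methylbut-2-enoyloxy]longipin-2-en-1-one | C/C=C(/C)C(=O)O[C@@H]1C[C@@H](OC(C)=O)C(C)(C)[C@@H]2[C@H]3C(=O)C=C(C)[C@@H]2[C@]31C
F6 | step 12 | (7R,9R)-7-hydroxy-9-[(Z)-2-methylbut-2-enoyloxy]longipin-2-en-1-one | C/C=C(/C)C(=O)O[C@@H]1C[C@@H](O)C(C)(C)[C@@H]2[C@H]3C(=O)C=C(C)[C@@H]2[C@]31C
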